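**Strategy**

The route rests on cutting the long-chain base at the C6=C7 E-alkene (Julia–Kocienski) and on building its remote stereo-element, the trans-cyclopropane (C12, C13 and the bridging CH2), by a reagent-controlled Simmons–Smith reaction. The ring carries no heteroatom, so C11, the carbon attached to C12, is used as a temporary CH2OH handle: (E)-hept-2-en-1-ol already holds C11–C17 and its hydroxyl directs a chiral zinc carbenoid. In one operation the ring is closed, two C–C bonds are formed and both stereocentres are set. C7–C10 are then added, the C1–C6 azido aldehyde comes from 2-deoxy-D-galactose, and the (R)-2-hydroxy acid from pentacosanoic acid by auxiliary-controlled hydroxylation.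

Key step: step 1

Remarks on the chemistry:
- Locants C1–C17 are those of the long-chain base (C1 = CH2OH, C2 = C–N, C12/C13 = ring carbons); C2′ is the carbinol carbon of the acyl chain. Hexose carbons C6→C1 become C1→C6 of the base.
- The N-acyl group is read as (R)-2-hydroxypentacosanoyl (C25: 23 carbons beyond C2′).
- The (4R,5R)-dioxaborolane ligand of step 1 is assumed to be a purchased reagent.
- CIP descriptors of some intermediates differ from those of the target only because substituent priorities change; the SMILES strings define the geometry.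

**Route**

Step 1
Reactants: 1 (E)-hept-2-en-1-ol; 2 diiodomethane
Product: 4 ((1S,2S)-2-butylcyclopropyl)methanol, via iodomethylzinc (E)-hept-2-en-1-olate 3 (not isolated)
Conditions: Et2Zn (2.2 equiv), 2 (4.4 equiv), DME, CH2Cl2, −10 °C; then 1 and (4R,5R)-2-butyl-N,N,N′,N′-tetramethyl-1,3,2-dioxaborolane-4,5-dicarboxamide (1.2 equiv), −10 °C → rt; aq NH4Cl, then aq KOH
Reagents that add atoms: none
Why: The hydroxyl of 1 is metalated by Zn(CH2I)2 to the iodomethylzinc alkoxide 3, whose oxygen binds the Lewis-acidic boron of the dioxaborolane while a ligand amide carbonyl holds the zinc carbenoid, so that CH2 is handed to the neighbouring alkene inside one chelate through a butterfly-type transition state. The closest known reaction type is the dioxaborolane-controlled variant of the hydroxyl-directed Simmons–Smith cyclopropanation of allylic alcohols. The three-membered ring is closed by a concerted, suprafacial [2+1] methylene transfer that makes both C–CH2 bonds at once, with no open-chain intermediate. The trans relationship of C12 and C13 is inherited stereospecifically from the E alkene, and the absolute configuration at both carbons is fixed by the (4R,5R) ligand, which for E-disubstituted primary allylic alcohols (cinnamyl alcohol being the reference case) should deliver CH2 to the face that gives the (1S,2S) alcohol. The step needs only enantioface selectivity, and the substrate secures it by offering a free primary allylic OH on an unhindered E-1,2-disubstituted alkene with no second alkene or Lewis-basic site to compete.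

Step 2
Reactants: 4 ((1S,2S)-2-butylcyclopropyl)methanol
Product: 5 (1S,2S)-1-butyl-2-(iodomethyl)cyclopropane
Conditions: PPh3, I2, imidazole, CH2Cl2, 0 °C, dark
Reagents that add atoms: iodine, II
Why: Appel-type iodination, in which the alkoxyphosphonium ion is displaced by iodide in an SN2 reaction at the primary carbon under neutral, cold conditions, so that no cyclopropylcarbinyl cation (and hence no homoallyl or cyclobutyl rearrangement) arises and neither ring stereocentre is touched.

Step 3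
Reactants: 5 (1S,2S)-1-butyl-2-(iodomethyl)cyclopropane; 6 but-3-yn-1-ol
Product: 8 5-[(1R,2S)-2-butylcyclopropyl]pent-3-yn-1-ol, via dilithium but-3-yn-1-olate acetylide 7 (not isolated)
Conditions: 6, n-BuLi (2.05 equiv), THF, −78 → 0 °C; DMPU, then 5, 0 °C → rt; aq NH4Cl
Reagents that add atoms: none
Why: Alkylation of a lithium acetylide (alkynol dianion), whose carbon terminus is far more nucleophilic than the lithium alkoxide and displaces iodide at the primary carbon by a closed-shell SN2 path that leaves the ring and both stereocentres untouched (the ring-carbon descriptor reads R only because the alkynyl CH2 now outranks the ring CH2).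

Step 4
Reactants: 8 5-[(1R,2S)-2-butylcyclopropyl]pent-3-yn-1-ol
Product: 9 5-[(1S,2S)-2-butylcyclopropyl]pentan-1-ol
Conditions: H2 (1 atm), 5% Pt/C, EtOAc, rt
Reagents that add atoms: none
Why: Heterogeneous hydrogenation of an isolated internal alkyne to the alkane, with platinum chosen over palladium because it hardly migrates the intermediate alkene toward the ring (no vinylcyclopropane forms), while a non-conjugated 1,2-dialkylcyclopropane is not hydrogenolysed in neutral solvent at 1 atm and rt.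

Step 5
Reactants: 9 5-[(1S,2S)-2-butylcyclopropyl]pentan-1-ol
Product: 10 5-({5-[(1S,2S)-2-butylcyclopropyl]pentyl}sulfanyl)-1-phenyl-1H-tetrazole
Conditions: 1-phenyl-1H-tetrazole-5-thiol, PPh3, DIAD, THF, 0 °C → rt
Reagents that add atoms: 1-phenyl-1H-tetrazole-5-thiol, Sc1nnnn1-c1ccccc1
Why: Mitsunobu thioetherification, in which the acidic tetrazolethiol is alkylated on sulfur by the primary alkoxyphosphonium ion in a clean SN2 step remote from the ring.

Step 6
Reactants: 10 5-({5-[(1S,2S)-2-butylcyclopropyl]pentyl}sulfanyl)-1-phenyl-1H-tetrazole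
Product: 11 5-({5-[(1S,2S)-2-butylcyclopropyl]pentyl}sulfonyl)-1-phenyl-1H-tetrazole
Conditions: (NH4)6Mo7O24·4H2O (cat.), 30% aq H2O2, EtOH, 0 °C → rt
Reagents that add atoms: hydrogen peroxide, OO
Why: Molybdate-catalysed peroxide oxidation of the sulfide to the sulfone, the standard entry to 1-phenyltetrazol-5-yl sulfones, with nothing else in the saturated chain or the dialkylcyclopropane to oxidise.

Step 7
Reactants: 12 2-deoxy-D-galactose
Product: 13 2-deoxy-6-O-trityl-D-lyxo-hexopyranose
Conditions: TrCl, pyridine, DMAP (cat.), rt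
Reagents that add atoms: trityl chloride, ClC(c1ccccc1)(c1ccccc1)c1ccccc1
Why: Selective tritylation, the bulky reagent reacting at the only primary hydroxyl (sugar O6, the future O1) and leaving the secondary and anomeric hydroxyls free.

Step 8
Reactants: 13 2-deoxy-6-O-trityl-D-lyxo-hexopyranose
Product: 14 2-deoxy-3,4-O-isopropylidene-6-O-trityl-D-lyxo-hexopyranose
Conditions: 2-methoxypropene, PPTS (cat.), DMF, 0 °C → rt; buffered aq work-up (pH 5)
Reagents that add atoms: 2-methoxypropene, COC(C)=C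
Why: Acid-catalysed acetonide formation by transketalisation with an enol ether, in which, with O6 blocked, the cis-3,4-diol of the pyranose is the only pair able to close a five-membered ketal and the hemiacetal hydroxyl stays free (any anomeric mixed ketal falls apart in the buffered work-up), no stereocentre being created.

Step 9
Reactants: 14 2-deoxy-3,4-O-isopropylidene-6-O-trityl-D-lyxo-hexopyranose
Product: 15 (1R)-1-[(4S,5R)-2,2-dimethyl-5-(prop-2-en-1-yl)-1,3-dioxolan-4-yl]-2-(trityloxy)ethan-1-ol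
Conditions: Ph3PCH3Br (3.5 equiv), KOtBu (3.3 equiv), THF, 0 °C → rt
Reagents that add atoms: methyltriphenylphosphonium bromide, C[P+](c1ccccc1)(c1ccccc1)c1ccccc1.[Br-]
Why: Wittig methylenation of a lactol through its open-chain hydroxy aldehyde tautomer (excess ylide, the first equivalent serving as base), which turns C6 into a vinyl-masked aldehyde and releases the ring oxygen as the free secondary hydroxyl at C2, the α-carbon being a CH2 so that nothing can epimerise.

Step 10
Reactants: 15 (1R)-1-[(4S,5R)-2,2-dimethyl-5-(prop-2-en-1-yl)-1,3-dioxolan-4-yl]-2-(trityloxy)ethan-1-ol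
Product: 17 (4S,5R)-4-[(1S)-1-azido-2-(trityloxy)ethyl]-2,2-dimethyl-5-(prop-2-en-1-yl)-1,3-dioxolane, via secondary triflate 16 (not isolated)
Conditions: Tf2O, pyridine, CH2Cl2, −30 °C; then NaN3, DMF, 0 °C → rt
Reagents that add atoms: sodium azide, [Na+].[N-]=[N+]=[N-]
Why: Sulfonate activation followed by SN2 displacement, the hindered secondary triflate being displaced by azide at or below rt with clean inversion so that the 2R carbinol becomes the 2S azide (the nitrogen-bearing stereocentre of the target), the low temperature also forestalling intramolecular azide–alkene cycloaddition.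

Step 11
Reactants: 17 (4S,5R)-4-[(1S)-1-azido-2-(trityloxy)ethyl]-2,2-dimethyl-5-(prop-2-en-1-yl)-1,3-dioxolane
Product: 19 2-[(4R,5S)-5-[(1S)-1-azido-2-(trityloxy)ethyl]-2,2-dimethyl-1,3-dioxolan-4-yl]acetaldehyde, via secondary ozonide 18 (not isolated)
Conditions: O3, CH2Cl2, −78 °C (Sudan III end point); Me2S, −78 °C → rt; used crude
Reagents that add atoms: ozone, [O-][O+]=O
Why: Ozonolysis with reductive work-up, the terminal alkene being the only ozone-reactive π bond (the indicator dye guards the trityl rings against over-ozonation) and dimethyl sulfide rather than a phosphine reducing the ozonide so that the azide survives.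

Step 12
Reactants: 11 5-({5-[(1S,2S)-2-butylcyclopropyl]pentyl}sulfonyl)-1-phenyl-1H-tetrazole; 19 2-[(4R,5S)-5-[(1S)-1-azido-2-(trityloxy)ethyl]-2,2-dimethyl-1,3-dioxolan-4-yl]acetaldehyde
Product: 21 (4S,5R)-4-[(1S)-1-azido-2-(trityloxy)ethyl]-5-{(2E)-7-[(1S,2S)-2-butylcyclopropyl]hept-2-en-1-yl}-2,2-dimethyl-1,3-dioxolane, via potassium sulfonyl carbanion 20 (not isolated)
Conditions: 11 (1.2 equiv), KHMDS, DME, −60 °C; then 19, −60 °C → rt; aq NH4Cl
Reagents that add atoms: none
Why: Julia–Kocienski olefination, in which the pre-formed sulfonyl carbanion adds to the aldehyde, the β-alkoxide takes over the tetrazole by Smiles rearrangement and SO2 and the tetrazololate are expelled, a sequence that with KHMDS in DME should favour the E alkene (C6=C7) for two unbranched partners, while pre-metalation leaves no free amide base to enolise the β-alkoxy aldehyde and no stereocentre is touched.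

Step 13
Reactants: 21 (4S,5R)-4-[(1S)-1-azido-2-(trityloxy)ethyl]-5-{(2E)-7-[(1S,2S)-2-butylcyclopropyl]hept-2-en-1-yl}-2,2-dimethyl-1,3-dioxolane
Product: 23 (1S)-1-[(4S,5R)-5-{(2E)-7-[(1S,2S)-2-butylcyclopropyl]hept-2-en-1-yl}-2,2-dimethyl-1,3-dioxolan-4-yl]-2-(trityloxy)ethan-1-amine, via iminophosphorane 22 (not isolated)
Conditions: PMe3 (1 M in THF), THF, rt; then H2O, rt
Reagents that add atoms: none
Why: Staudinger reduction, in which the small phosphine attacks the hindered azide, N2 is lost and the iminophosphorane is hydrolysed at rt, a chemoselective azide-to-amine conversion that leaves the alkene and the cyclopropane (which hydrogenation would endanger) untouched.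

Step 14
Reactants: 24 pentacosanoic acid
Product: 26 (4R)-4-benzyl-3-pentacosanoyl-1,3-oxazolidin-2-one, via pivalic mixed anhydride 25 (not isolated)
Conditions: PivCl, Et3N, THF, −20 → 0 °C; then (R)-4-benzyl-1,3-oxazolidin-2-one, LiCl, rt
Reagents that add atoms: (R)-4-benzyl-1,3-oxazolidin-2-one, O=C1N[C@H](Cc2ccccc2)CO1
Why: N-Acylation of an oxazolidinone auxiliary through the pivalic mixed anhydride (LiCl/Et3N activation of the N–H), a standard way to load long-chain acids, the only stereocentre being that of the auxiliary.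

Step 15
Reactants: 26 (4R)-4-benzyl-3-pentacosanoyl-1,3-oxazolidin-2-one
Product: 28 (4R)-4-benzyl-3-[(2R)-2-hydroxypentacosanoyl]-1,3-oxazolidin-2-one, via sodium Z-enolate 27 (not isolated)
Conditions: NaHMDS, THF (dilute), −78 °C; 2-(phenylsulfonyl)-3-phenyloxaziridine, −78 °C; AcOH quench
Reagents that add atoms: trans-2-(phenylsulfonyl)-3-phenyloxaziridine, O=S(=O)(c1ccccc1)N1OC1c1ccccc1
Why: Auxiliary-controlled enolate hydroxylation, in which the chelated sodium Z-enolate is oxygenated by the N-sulfonyloxaziridine on the face away from the benzyl group, which with the (R)-auxiliary should set C2′ as R.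

Step 16
Reactants: 28 (4R)-4-benzyl-3-[(2R)-2-hydroxypentacosanoyl]-1,3-oxazolidin-2-one
Product: 30 (2R)-2-hydroxypentacosanoic acid, via peroxy acid 29 (not isolated)
Conditions: LiOH, 30% H2O2, THF/H2O (3:1), 0 °C; aq Na2SO3; aq HCl to pH 2
Reagents that add atoms: hydrogen peroxide (acting as LiOOH), OO
Why: Hydroperoxide cleavage of the N-acyl oxazolidinone, in which the small α-effect nucleophile attacks the exocyclic carbonyl selectively, sulfite reduces the peracid and the α-stereocentre is not epimerised under these cold conditions.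

Step 17
Reactants: 23 (1S)-1-[(4S,5R)-5-{(2E)-7-[(1S,2S)-2-butylcyclopropyl]hept-2-en-1-yl}-2,2-dimethyl-1,3-dioxolan-4-yl]-2-(trityloxy)ethan-1-amine; 30 (2R)-2-hydroxypentacosanoic acid
Product: 31 (2R)-N-{(1S)-1-[(4S,5R)-5-{(2E)-7-[(1S,2S)-2-butylcyclopropyl]hept-2-en-1-yl}-2,2-dimethyl-1,3-dioxolan-4-yl]-2-(trityloxy)ethyl}-2-hydroxypentacosanamide
Conditions: EDC·HCl, HOBt, i-Pr2NEt, CH2Cl2/THF, rt → 35 °C
Reagents that add atoms: none
Why: Carbodiimide/HOBt amide coupling, in which the primary amine is acylated by the active ester far faster than the free secondary hydroxyl and the mild activation keeps C2′ intact.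

Step 18
Reactants: 31 (2R)-N-{(1S)-1-[(4S,5R)-5-{(2E)-7-[(1S,2S)-2-butylcyclopropyl]hept-2-en-1-yl}-2,2-dimethyl-1,3-dioxolan-4-yl]-2-(trityloxy)ethyl}-2-hydroxypentacosanamide
Product: 32 (2R)-N-{(2S,3S,4R,6E)-11-[(1S,2S)-2-butylcyclopropyl]-1,3,4-trihydroxyundec-6-en-2-yl}-2-hydroxypentacosanamide (target)
Conditions: 1 M aq HCl/THF (1:4), 40 °C; NaHCO3
Reagents that add atoms: none
Why: Acid hydrolysis of the isopropylidene ketal and the trityl ether in one operation, dilute aqueous acid at 40 °C being mild enough for the isolated alkene, the dialkylcyclopropane and the amide (no N→O acyl shift) and touching no stereocentre.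

**Compound list**

1 | (E)-hept-2-en-1-ol | CCCC/C=C/CO | starting material
2 | diiodomethane | ICI | starting material
3 | iodomethylzinc (E)-hept-2-en-1-olate | CCCC/C=C/CO[Zn]CI | intermediate (not isolated)
4 | ((1S,2S)-2-butylcyclopropyl)methanol | OC[C@H]1C[C@@H]1CCCC | intermediate
5 | (1S,2S)-1-butyl-2-(iodomethyl)cyclopropane | IC[C@H]1C[C@@H]1CCCC | intermediate
6 | but-3-yn-1-ol | C#CCCO | starting material
7 | dilithium salt of but-3-yn-1-ol (alkoxide acetylide) | [Li+].[Li+].[C-]#CCC[O-] | intermediate (not isolated)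
8 | 5-[(1R,2S)-2-butylcyclopropyl]pent-3-yn-1-ol | OCCC#CC[C@H]1C[C@@H]1CCCC | intermediate
9 | 5-[(1S,2S)-2-butylcyclopropyl]pentan-1-ol | OCCCCC[C@H]1C[C@@H]1CCCC | intermediate
10 | 5-({5-[(1S,2S)-2-butylcyclopropyl]pentyl}sulfanyl)-1-phenyl-1H-tetrazole | c1ccccc1-n1nnnc1SCCCCC[C@H]2C[C@@H]2CCCC | intermediate
11 | 5-({5-[(1S,2S)-2-butylcyclopropyl]pentyl}sulfonyl)-1-phenyl-1H-tetrazole | c1ccccc1-n1nnnc1S(=O)(=O)CCCCC[C@H]2C[C@@H]2CCCC | intermediate
12 | 2-deoxy-D-galactose (2-deoxy-D-lyxo-hexopyranose) | OC[C@H]1OC(O)C[C@@H](O)[C@H]1O | starting material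
13 | 2-deoxy-6-O-trityl-D-lyxo-hexopyranose | c1ccccc1C(c1ccccc1)(c1ccccc1)OC[C@H]2OC(O)C[C@@H](O)[C@H]2O | intermediate
14 | 2-deoxy-3,4-O-isopropylidene-6-O-trityl-D-lyxo-hexopyranose | c1ccccc1C(c1ccccc1)(c1ccccc1)OC[C@H]2OC(O)C[C@H]3OC(C)(C)O[C@@H]23 | intermediate
15 | (1R)-1-[(4S,5R)-2,2-dimethyl-5-(prop-2-en-1-yl)-1,3-dioxolan-4-yl]-2-(trityloxy)ethan-1-ol | c1ccccc1C(c1ccccc1)(c1ccccc1)OC[C@@H](O)[C@@H]2OC(C)(C)O[C@@H]2CC=C | intermediate
16 | (1R)-1-[(4R,5R)-2,2-dimethyl-5-(prop-2-en-1-yl)-1,3-dioxolan-4-yl]-2-(trityloxy)ethyl trifluoromethanesulfonate | c1ccccc1C(c1ccccc1)(c1ccccc1)OC[C@@H](OS(=O)(=O)C(F)(F)F)[C@@H]2OC(C)(C)O[C@@H]2CC=C | intermediate (not isolated)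
17 | (4S,5R)-4-[(1S)-1-azido-2-(trityloxy)ethyl]-2,2-dimethyl-5-(prop-2-en-1-yl)-1,3-dioxolane | c1ccccc1C(c1ccccc1)(c1ccccc1)OC[C@H](N=[N+]=[N-])[C@@H]2OC(C)(C)O[C@@H]2CC=C | intermediate
18 | (4S,5R)-4-[(1S)-1-azido-2-(trityloxy)ethyl]-2,2-dimethyl-5-(1,2,4-trioxolan-3-ylmethyl)-1,3-dioxolane (both epimers at the trioxolane carbon) | c1ccccc1C(c1ccccc1)(c1ccccc1)OC[C@H](N=[N+]=[N-])[C@@H]2OC(C)(C)O[C@@H]2CC3OCOO3 | intermediate (not isolated)
19 | 2-[(4R,5S)-5-[(1S)-1-azido-2-(trityloxy)ethyl]-2,2-dimethyl-1,3-dioxolan-4-yl]acetaldehyde | c1ccccc1C(c1ccccc1)(c1ccccc1)OC[C@H](N=[N+]=[N-])[C@@H]2OC(C)(C)O[C@@H]2CC=O | intermediate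
20 | potassium salt of 11 deprotonated at the SO2–CH2 carbon | c1ccccc1-n1nnnc1S(=O)(=O)[CH-]CCCC[C@H]2C[C@@H]2CCCC.[K+] | intermediate (not isolated)
21 | (4S,5R)-4-[(1S)-1-azido-2-(trityloxy)ethyl]-5-{(2E)-7-[(1S,2S)-2-butylcyclopropyl]hept-2-en-1-yl}-2,2-dimethyl-1,3-dioxolane | c1ccccc1C(c1ccccc1)(c1ccccc1)OC[C@H](N=[N+]=[N-])[C@@H]2OC(C)(C)O[C@@H]2C/C=C/CCCC[C@H]3C[C@@H]3CCCC | intermediate
22 | N-(trimethyl-λ5-phosphanylidene) derivative of amine 23 | c1ccccc1C(c1ccccc1)(c1ccccc1)OC[C@H](N=P(C)(C)C)[C@@H]2OC(C)(C)O[C@@H]2C/C=C/CCCC[C@H]3C[C@@H]3CCCC | intermediate (not isolated)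
23 | (1S)-1-[(4S,5R)-5-{(2E)-7-[(1S,2S)-2-butylcyclopropyl]hept-2-en-1-yl}-2,2-dimethyl-1,3-dioxolan-4-yl]-2-(trityloxy)ethan-1-amine | c1ccccc1C(c1ccccc1)(c1ccccc1)OC[C@H](N)[C@@H]2OC(C)(C)O[C@@H]2C/C=C/CCCC[C@H]3C[C@@H]3CCCC | intermediate
24 | pentacosanoic acid | CCCCCCCCCCCCCCCCCCCCCCCCC(=O)O | starting material
25 | pentacosanoic pivalic anhydride | CCCCCCCCCCCCCCCCCCCCCCCCC(=O)OC(=O)C(C)(C)C | intermediate (not isolated)
26 | (4R)-4-benzyl-3-pentacosanoyl-1,3-oxazolidin-2-one | CCCCCCCCCCCCCCCCCCCCCCCCC(=O)N1[C@H](Cc2ccccc2)COC1=O | intermediate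
27 | sodium (Z)-enolate of 26 | CCCCCCCCCCCCCCCCCCCCCCC/C=C(\[O-])N1[C@H](Cc2ccccc2)COC1=O.[Na+] | intermediate (not isolated)
28 | (4R)-4-benzyl-3-[(2R)-2-hydroxypentacosanoyl]-1,3-oxazolidin-2-one | CCCCCCCCCCCCCCCCCCCCCCC[C@@H](O)C(=O)N1[C@H](Cc2ccccc2)COC1=O | intermediate
29 | (2R)-2-hydroxypentacosaneperoxoic acid | CCCCCCCCCCCCCCCCCCCCCCC[C@@H](O)C(=O)OO | intermediate (not isolated)
30 | (2R)-2-hydroxypentacosanoic acid | CCCCCCCCCCCCCCCCCCCCCCC[C@@H](O)C(=O)O | intermediate
31 | (2R)-N-{(1S)-1-[(4S,5R)-5-{(2E)-7-[(1S,2S)-2-butylcyclopropyl]hept-2-en-1-yl}-2,2-dimethyl-1,3-dioxolan-4-yl]-2-(trityloxy)ethyl}-2-hydroxypentacosanamide | CCCCCCCCCCCCCCCCCCCCCCC[C@@H](O)C(=O)N[C@@H](COC(c1ccccc1)(c1ccccc1)c1ccccc1)[C@@H]2OC(C)(C)O[C@@H]2C/C=C/CCCC[C@H]3C[C@@H]3CCCC | intermediate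
32 | (2R)-N-{(2S,3S,4R,6E)-11-[(1S,2S)-2-butylcyclopropyl]-1,3,4-trihydroxyundec-6-en-2-yl}-2-hydroxypentacosanamide | CCCCCCCCCCCCCCCCCCCCCCC[C@@H](O)C(=O)N[C@@H](CO)[C@H](O)[C@H](O)C/C=C/CCCC[C@H]1C[C@@H]1CCCC | target

**Totals and risks**

Total step count: 18.
Longest linear sequence: 10 steps (steps 1–6, 12, 13, 17, 18, from (E)-hept-2-en-1-ol).

The three steps most likely to fail:

Step 12 (union at C6=C7). The sulfonyl carbanion may deprotonate the enolisable β-alkoxy aldehyde, after which the C4 ketal oxygen is expelled (E1cB), or the E selectivity may fall short. The fallback replaces carbonyl olefination by olefin cross-metathesis and sets out from alcohol 9 and azido alkene 17. Alcohol 9 is oxidised (Dess–Martin periodinane, NaHCO3, CH2Cl2) to 5-[(1S,2S)-2-butylcyclopropyl]pentanal F1, which is methylenated (Ph3P=CH2, THF) to (1S,2S)-1-butyl-2-(hex-5-en-1-yl)cyclopropane F2. F2 (in excess) and 17 are joined with the phosphine-free Hoveyda–Grubbs second-generation catalyst (CH2Cl2, 40 °C) with loss of ethene, the Z isomer being removed on AgNO3-impregnated silica. The route is re-entered at 21; steps 5, 6 and 11 are then not needed.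

Step 3 (C10–C11 bond). Displacement at the β-branched primary iodide may be sluggish, or the cyclopropylcarbinyl iodide may open to a homoallyl iodide before it is alkylated. The fallback avoids any cyclopropylcarbinyl electrophile and sets out from alcohol 4. Oxidation (Dess–Martin periodinane, CH2Cl2) gives (1S,2S)-2-butylcyclopropane-1-carbaldehyde F3. A Wittig reaction with the ylide from (4-hydroxybutyl)triphenylphosphonium bromide and two equivalents of KHMDS (THF, −78 °C → rt) gives (4Z)-5-[(1S,2S)-2-butylcyclopropyl]pent-4-en-1-ol F4. Diimide (dipotassium azodicarboxylate, AcOH, MeOH) saturates the alkene next to the ring without touching the ring and returns to 9.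

Step 9 (opening of the lactol). The open-chain aldehyde is present only in small amount and, as a 2-deoxy-3-alkoxy aldehyde, may lose its β-oxygen by elimination under the basic ylide conditions. The fallback opens the ring by reduction instead of olefination and sets out from lactol 14. NaBH4 (MeOH, 0 °C) gives 2-[(4R,5S)-5-[(1R)-1-hydroxy-2-(trityloxy)ethyl]-2,2-dimethyl-1,3-dioxolan-4-yl]ethan-1-ol F5. Selective silylation of the primary hydroxyl (TBSCl, imidazole, CH2Cl2, −20 °C) gives (1R)-1-[(4S,5R)-5-[2-(tert-butyldimethylsilyloxy)ethyl]-2,2-dimethyl-1,3-dioxolan-4-yl]-2-(trityloxy)ethan-1-ol F6. Triflation as in step 10 gives the triflate ester of F6 F7 (not isolated), and azide displacement gives (4S,5R)-4-[(1S)-1-azido-2-(trityloxy)ethyl]-5-[2-(tert-butyldimethylsilyloxy)ethyl]-2,2-dimethyl-1,3-dioxolane F8. TBAF (THF, 0 °C) gives 2-[(4R,5S)-5-[(1S)-1-azido-2-(trityloxy)ethyl]-2,2-dimethyl-1,3-dioxolan-4-yl]ethan-1-ol F9. Dess–Martin oxidation returns to aldehyde 19; steps 10 and 11 are replaced as well.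

**Further compounds**

F1 | step 12 | 5-[(1S,2S)-2-butylcyclopropyl]pentanal | O=CCCCC[C@H]1C[C@@H]1CCCC
F2 | step 12 | (1S,2S)-1-butyl-2-(hex-5-en-1-yl)cyclopropane | C=CCCCC[C@H]1C[C@@H]1CCCC
F3 | step 3 | (1S,2S)-2-butylcyclopropane-1-carbaldehyde | O=C[C@H]1C[C@@H]1CCCC
F4 | step 3 | (4Z)-5-[(1S,2S)-2-butylcyclopropyl]pent-4-en-1-ol | OCCC/C=C\[C@H]1C[C@@H]1CCCC
F5 | step 9 | 2-[(4R,5S)-5-[(1R)-1-hydroxy-2-(trityloxy)ethyl]-2,2-dimethyl-1,3-dioxolan-4-yl]ethan-1-ol | c1ccccc1C(c1ccccc1)(c1ccccc1)OC[C@@H](O)[C@@H]2OC(C)(C)O[C@@H]2CCO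
F6 | step 9 | (1R)-1-[(4S,5R)-5-[2-(tert-butyldimethylsilyloxy)ethyl]-2,2-dimethyl-1,3-dioxolan-4-yl]-2-(trityloxy)ethan-1-ol | c1ccccc1C(c1ccccc1)(c1ccccc1)OC[C@@H](O)[C@@H]2OC(C)(C)O[C@@H]2CCO[Si](C)(C)C(C)(C)C
F7 | step 9 | triflate ester of F6 at the secondary hydroxyl | c1ccccc1C(c1ccccc1)(c1ccccc1)OC[C@@H](OS(=O)(=O)C(F)(F)F)[C@@H]2OC(C)(C)O[C@@H]2CCO[Si](C)(C)C(C)(C)C
F8 | step 9 | (4S,5R)-4-[(1S)-1-azido-2-(trityloxy)ethyl]-5-[2-(tert-butyldimethylsilyloxy)ethyl]-2,2-dimethyl-1,3-dioxolane | c1ccccc1C(c1ccccc1)(c1ccccc1)OC[C@H](N=[N+]=[N-])[C@@H]2OC(C)(C)O[C@@H]2CCO[Si](C)(C)C(C)(C)C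
F9 | step 9 | 2-[(4R,5S)-5-[(1S)-1-azido-2-(trityloxy)ethyl]-2,2-dimethyl-1,3-dioxolan-4-yl]ethan-1-ol | c1ccccc1C(c1ccccc1)(c1ccccc1)OC[C@H](N=[N+]=[N-])[C@@H]2OC(C)(C)O[C@@H]2CCO
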